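All constants come from no measurement; the result is computed.

Follow the substrate through these flasks and mark each place where it can leave the road to target.

    intermediate B → target (k1 = 2.7 × 10⁻⁴ min⁻¹, Ea1 = 88.0 kJ mol⁻¹)
    crystals ⇌ target, rate k2*(cs2 - [target]) while solid is left; crystals form when [target] > cs2 (cs2 = 0.076 M, k2 = 0.19 min⁻¹)
    intermediate A → intermediate B (k3 = 1.6 × 10⁻⁴ min⁻¹, Ea3 = 105 kJ mol⁻¹)
    substrate + coupling partner → intermediate A (k4 = 0.0011 M⁻¹ min⁻¹, Ea4 = 76.0 kJ mol⁻¹)
    coupling partner + intermediate B → intermediate C (k5 = 0.0028 M⁻¹ min⁻¹, Ea5 = 54.0 kJ mol⁻¹)
    intermediate C → side product B (k6 = 0.0085 min⁻¹, Ea6 = 82.0 kJ mol⁻¹)
    intermediate A → side product A (k7 = 3.5 × 10⁻⁴ min⁻¹, Ea7 = 94.0 kJ mol⁻¹)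
    (constants at 0 °C)

| flask | substrate | coupling partner | temperature | time | remark |
|---|---|---|---|---|---|
| eta | 0.10 M (in portions, 3) | 0.400 M | 0 °C | 10 h | the portions of substrate follow each other after 2.0 h, the first at the start |
| epsilon | 0.10 M (in portions, 3) | 0.400 M | 60 °C | 10 h | the portions of substrate follow each other after 2.0 h, the first at the start |
| gamma | 0.10 M (in portions, 3) | 0.400 M | 30 °C | 10 h | the portions of substrate follow each other after 2.0 h, the first at the start |

- target is meant together with its crystals
- solid, in amounts per volume of the solution: crystals
- the constants hold at 0 °C; other temperatures follow from the activation energies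

- which flask leads in share of target in all that became target or side product A or side product B ("all alike" within 1.5 percentage points) (eta / epsilon / gamma / all alike)
- share of target in all that became target or side product A or side product B, eta
- share of target in all that became target or side product A or side product B, epsilon
- share of target in all that became target or side product A or side product B, gamma

Substrate and coupling partner give intermediate A, and there the first fork stands: intermediate A turns into intermediate B or into side product A. The second fork stands at intermediate B, which turns into target or takes up coupling partner and ends, by way of intermediate C, as side product B.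

My bench rule is that a fork with first-order arms, at fixed temperature, divides material in the ratio of its arm constants, whatever the time course, so I look for what stays nearly constant and freeze it. The coupling partner is charged at 0.400 M against 0.10 M of substrate, so I freeze it at its charge, which makes the arm to intermediate C pseudo-first-order.

In epsilon, at 60 °C, the first fork sends 52.2% on towards target and the second 78.1%. Their product is 40.8%, and this product of the two fork fractions, the road share, is what I carry. With the constants as given for eta it is 6.09%.

The rule holds for material that has passed the forks, so I find its border with a ratio: the time the last portion has from its addition to the end of the run, 6.00 h, over the lifetime of substrate under the frozen partner. That ratio is 65.6 in epsilon and 4.34 in gamma, but 0.158 in eta, where the lifetime is 37.9 h. So the rule stops at eta, and there I commit only to a share below 6.09%, while for epsilon I commit to 40.8%.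

The forecast names epsilon as the leader, with 1.8% for eta, 42% for epsilon and 24% for gamma, and says of the cold flask that “the sequence barely progresses in 10 h”. Its figure for epsilon is higher than my road share.

The simulation puts epsilon ahead, at 42.2%, with gamma at 23.8% and eta at 1.75%, so the road share for epsilon lies 1.4 percentage points under the result. In epsilon the coupling partner stands at 73% of its charge after 10.0 h, below the value at which I froze it. For gamma, at 30 °C, the same two fork fractions multiply to a road share of 21.9%, and the gamma flask gives 23.8%.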